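**Plan**

- Rings: A is the benzo ring of the chroman, B the 2-aryl ring, C the pyran ring, P the phloroglucinol ring. Retrosynthetic cuts, in order: the five O–benzyl bonds; the ring P–acyl bond (through a bromine held on ring P); C4–C4a of ring C; C4–C1' to ring P; the C2–O aryl ether; the C2–C3 bond.
- Enabling feature: C4 carries ring P, whose oxygens at C2', C4' and C6' make a C4 cation easy to form, and ring A carbon C4a lies ortho to O1 and para to the C7 oxygen, so it can attack that cation.
- Forward order: ring B aldehyde, allylation (C2–C3), aryl ether to ring A (C2–O), alkene cleaved to the C4 aldehyde, ring P added (C4–C1'), ring C closed (the only ring made), acyl chain joined to ring P, debenzylation.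
- Stereochemistry: C2 comes from a reagent-controlled allylboration (S) followed by Mitsunobu inversion (R). C4 is set from C2 in the ring closure (2,4-cis, 4R).
- Ring B carries a triflate until ring C is closed so that C2 cannot ionise; the ring P bromine fixes where the acyl group goes, so no late acylation has to choose between rings P and A.

Key step: step 8

Remark: the target is (2R,4R), the 2,4-cis chroman. The carbinol that enters the key step is used as the mixture of its two C4 epimers, because this centre becomes planar on ionisation.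

**Route**

Step 1
Reactants: 1 4-hydroxybenzaldehyde
Product: 2 4-formylphenyl trifluoromethanesulfonate
Conditions: Tf2O, pyridine, CH2Cl2, 0 °C
Reagents that add atoms: trifluoromethanesulfonic anhydride, O=S(=O)(OS(=O)(=O)C(F)(F)F)C(F)(F)F
Why: Sulfonylation of the phenol should be clean; the triflate withdraws electron density from the future ring B, has no acidic α-hydrogen that an aryllithium could remove (as a mesylate has), and can later be cleaved at room temperature.

Step 2
Reactants: 2 4-formylphenyl trifluoromethanesulfonate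
Product: 4 4-[(1S)-1-hydroxybut-3-en-1-yl]phenyl trifluoromethanesulfonate, via borinate ester 3 (not isolated)
Conditions: (−)-Ipc2BOMe [from (+)-α-pinene], allylMgBr, Et2O, −78 °C to rt; then 2, −78 °C; then HOCH2CH2NH2, rt
Reagents that add atoms: allylmagnesium bromide, C=CC[Mg]Br
Why: Brown asymmetric allylboration: the B-allyl borane made in the flask adds through a closed chair transition state, the (+)-α-pinene-derived isopinocampheyl groups steering the allyl group to the si face of the aldehyde, so the S carbinol is expected, and the amine work-up frees the alcohol without exposing the triflate to hydroxide.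

Step 3
Reactants: 4 4-[(1S)-1-hydroxybut-3-en-1-yl]phenyl trifluoromethanesulfonate; 5 3-(benzyloxy)phenol
Product: 6 4-{(1R)-1-[3-(benzyloxy)phenoxy]but-3-en-1-yl}phenyl trifluoromethanesulfonate
Conditions: PPh3, DIAD, THF, 0 °C to rt
Reagents that add atoms: none
Why: Mitsunobu etherification: the phenol displaces the oxyphosphonium group in an SN2 reaction with inversion, S to R, which sets C2 of the target, and the electron-poor aryl group disfavours an ionising pathway that would erode the configuration.

Step 4
Reactants: 6 4-{(1R)-1-[3-(benzyloxy)phenoxy]but-3-en-1-yl}phenyl trifluoromethanesulfonate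
Product: 8 4-{(1R)-1-[3-(benzyloxy)phenoxy]-3-oxopropyl}phenyl trifluoromethanesulfonate, via diol 7 (not isolated)
Conditions: OsO4 (2 mol %), NaIO4, 2,6-lutidine, dioxane/H2O, rt
Reagents that add atoms: osmium tetroxide, O=[Os](=O)(=O)=O; sodium periodate, [Na+].[O-]I(=O)(=O)=O; water, O
Why: Lemieux–Johnson oxidative cleavage (osmium-catalysed dihydroxylation, then periodate cleavage of the diol, buffered by 2,6-lutidine) should turn the terminal alkene into the aldehyde without touching the aryl ethers, the triflate or the stereocentre; the β-aryloxy aldehyde is used at once because base could eliminate the aryloxide.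

Step 5
Reactants: 9 phloroglucinol
Product: 10 1,3,5-tris(benzyloxy)benzene
Conditions: BnBr, K2CO3, DMF, rt
Reagents that add atoms: benzyl bromide, BrCc1ccccc1
Why: Threefold Williamson etherification of the phenol; C-benzylated by-products, the known side reaction of phloroglucinol, are expected to be removable by crystallisation.

Step 6
Reactants: 10 1,3,5-tris(benzyloxy)benzene
Product: 11 1,3,5-tris(benzyloxy)-2,4-dibromobenzene
Conditions: NBS (2.05 equiv), CH2Cl2, −20 °C to rt, dark
Reagents that add atoms: N-bromosuccinimide, O=C1CCC(=O)N1Br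
Why: Electrophilic aromatic bromination of the highly activated ring; each bromine lowers the reactivity, so two equivalents should stop at the dibromide, in which one C–Br bond will become the C4–C1' bond and the other marks the carbon that later takes the acyl group.

Step 7
Reactants: 11 1,3,5-tris(benzyloxy)-2,4-dibromobenzene; 8 4-{(1R)-1-[3-(benzyloxy)phenoxy]-3-oxopropyl}phenyl trifluoromethanesulfonate
Product: 13 4-{(1R)-1-[3-(benzyloxy)phenoxy]-3-hydroxy-3-[2,4,6-tris(benzyloxy)-3-bromophenyl]propyl}phenyl trifluoromethanesulfonate (both carbinol epimers), via aryllithium 12 (not isolated)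
Conditions: n-BuLi (1.0 equiv), THF, −78 °C; then 8, −78 °C; aq. NH4Cl
Reagents that add atoms: none
Why: Bromine–lithium exchange at one of the two equivalent C–Br bonds followed by 1,2-addition of the aryllithium to the aldehyde, which at −78 °C should outrun enolisation and attack at the sulfonyl sulfur; the new carbinol centre forms without control, which does not matter because step 8 makes it planar.

Step 8
Reactants: 13 4-{(1R)-1-[3-(benzyloxy)phenoxy]-3-hydroxy-3-[2,4,6-tris(benzyloxy)-3-bromophenyl]propyl}phenyl trifluoromethanesulfonate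
Product: 14 4-{(2R,4R)-7-(benzyloxy)-4-[2,4,6-tris(benzyloxy)-3-bromophenyl]chroman-2-yl}phenyl trifluoromethanesulfonate
Conditions: Bi(OTf)3 (5 mol %), CH2Cl2, −40 to 0 °C
Reagents that add atoms: none
Why: The Lewis acid Bi(OTf)3 (or the trace of triflic acid it releases) ionises the C4 carbinol of either epimer to one benzylic cation that the ortho and para benzyloxy groups of ring P stabilise (the bromine, meta to the cationic carbon, costs little), ring A adds to it through the carbon para to its benzyloxy group and ortho to the ether oxygen, and proton loss restores the arene; this is an intramolecular Friedel–Crafts alkylation of the kind known for aryl 3-aryl-3-hydroxypropyl ethers giving 4-arylchromans. Ring C closes as a six-membered ring by the C4–C4a bond: the attacking π-bond C4a–C8a of ring A ends up inside the new ring (endo mode for the nucleophile), while the departing water leaves from outside it (exo mode at the electrophilic carbon). The new stereocentre C4 is controlled by the existing C2 centre: in the chair-like transition state the C2 aryl group is equatorial and the planar cation is attacked on the face that lets ring P become equatorial too, which should give the 2,4-cis product, 4R from 2R. Three selectivities are needed: site selectivity on ring A, secured by the crowding of the carbon between the two oxygens; ionisation at C4 and not at C2, secured by the triflate that makes ring B electron-poor (it also keeps ring B from closing an indane); and ring closure ahead of proton loss to a styrene, secured by the low temperature and the fast six-membered intramolecular trapping.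

Step 9
Reactants: 14 4-{(2R,4R)-7-(benzyloxy)-4-[2,4,6-tris(benzyloxy)-3-bromophenyl]chroman-2-yl}phenyl trifluoromethanesulfonate
Product: 16 (2R,4R)-7-(benzyloxy)-2-[4-(benzyloxy)phenyl]-4-[2,4,6-tris(benzyloxy)-3-bromophenyl]chroman, via phenol 15 (not isolated)
Conditions: Et4NOH (aq.), 1,4-dioxane, rt; then BnBr, rt
Reagents that add atoms: benzyl bromide, BrCc1ccccc1
Why: Hydroxide attacks the sulfur of the aryl triflate (S–O cleavage, a known room-temperature deprotection) and the phenoxide is benzylated in the same pot (Williamson etherification), so that it has little time to open ring C through a quinone methide; with ring C closed the electron-poor ring B is no longer needed and all five phenols now carry the same group.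

Step 10
Reactants: 17 9-phenylnonanoic acid
Product: 19 N-methoxy-N-methyl-9-phenylnonanamide, via acyl imidazole 18 (not isolated)
Conditions: CDI, CH2Cl2, rt; then MeNH(OMe)·HCl, rt
Reagents that add atoms: N,O-dimethylhydroxylamine hydrochloride, CNOC.Cl
Why: Amide coupling through the acyl imidazole gives the Weinreb amide, the acyl donor for step 11.

Step 11
Reactants: 16 (2R,4R)-7-(benzyloxy)-2-[4-(benzyloxy)phenyl]-4-[2,4,6-tris(benzyloxy)-3-bromophenyl]chroman; 19 N-methoxy-N-methyl-9-phenylnonanamide
Product: 22 1-{2,4,6-tris(benzyloxy)-3-[(2R,4R)-7-(benzyloxy)-2-[4-(benzyloxy)phenyl]chroman-4-yl]phenyl}-9-phenylnonan-1-one, via aryllithium 20 (not isolated), via lithium hemiaminal 21 (not isolated)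
Conditions: n-BuLi, THF, −78 °C; then 19, −78 to 0 °C; aq. NH4Cl
Reagents that add atoms: none
Why: Bromine–lithium exchange, faster at −78 °C than any attack on the benzyl ethers, then acyl substitution on the Weinreb amide, whose chelated tetrahedral adduct survives until work-up and so prevents a second addition; the position of the acyl group on ring P is fixed by the bromine.

Step 12
Reactants: 22 1-{2,4,6-tris(benzyloxy)-3-[(2R,4R)-7-(benzyloxy)-2-[4-(benzyloxy)phenyl]chroman-4-yl]phenyl}-9-phenylnonan-1-one
Product: 23 1-{2,4,6-trihydroxy-3-[(2R,4R)-7-hydroxy-2-(4-hydroxyphenyl)chroman-4-yl]phenyl}-9-phenylnonan-1-one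
Conditions: H2 (1 atm), Pd/C (10 %), EtOAc/MeOH, rt
Reagents that add atoms: none
Why: Hydrogenolysis of the five benzyl ethers over palladium under neutral conditions, which should leave C2 and C4 untouched; the hydrogen-bonded acylphloroglucinol ketone and the cyclic benzylic C2–O1 ether are of the kinds that normally survive such debenzylations.

**Compound list**

1 | 4-hydroxybenzaldehyde | O=Cc1ccc(O)cc1 | starting material
2 | 4-formylphenyl trifluoromethanesulfonate | O=Cc1ccc(OS(=O)(=O)C(F)(F)F)cc1 | intermediate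
3 | (1S)-1-[4-(trifluoromethylsulfonyloxy)phenyl]but-3-en-1-yl diisopinocampheylborinate | C=CC[C@H](OB([C@@H]1C[C@@H]2C[C@H]([C@H]1C)C2(C)C)[C@@H]1C[C@@H]2C[C@H]([C@H]1C)C2(C)C)c1ccc(OS(=O)(=O)C(F)(F)F)cc1 | intermediate
4 | 4-[(1S)-1-hydroxybut-3-en-1-yl]phenyl trifluoromethanesulfonate | C=CC[C@H](O)c1ccc(OS(=O)(=O)C(F)(F)F)cc1 | intermediate
5 | 3-(benzyloxy)phenol | Oc1cccc(OCc2ccccc2)c1 | starting material
6 | 4-{(1R)-1-[3-(benzyloxy)phenoxy]but-3-en-1-yl}phenyl trifluoromethanesulfonate | C=CC[C@H](c1ccc(OS(=O)(=O)C(F)(F)F)cc1)Oc1cccc(OCc2ccccc2)c1 | intermediate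
7 | 4-{(1R)-1-[3-(benzyloxy)phenoxy]-3,4-dihydroxybutyl}phenyl trifluoromethanesulfonate (both C3 epimers) | OCC(O)C[C@H](c1ccc(OS(=O)(=O)C(F)(F)F)cc1)Oc1cccc(OCc2ccccc2)c1 | intermediate
8 | 4-{(1R)-1-[3-(benzyloxy)phenoxy]-3-oxopropyl}phenyl trifluoromethanesulfonate | O=CC[C@H](c1ccc(OS(=O)(=O)C(F)(F)F)cc1)Oc1cccc(OCc2ccccc2)c1 | intermediate
9 | phloroglucinol | Oc1cc(O)cc(O)c1 | starting material
10 | 1,3,5-tris(benzyloxy)benzene | c1ccc(COc2cc(OCc3ccccc3)cc(OCc3ccccc3)c2)cc1 | intermediate
11 | 1,3,5-tris(benzyloxy)-2,4-dibromobenzene | Brc1c(OCc2ccccc2)cc(OCc2ccccc2)c(Br)c1OCc1ccccc1 | intermediate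
12 | [2,4,6-tris(benzyloxy)-3-bromophenyl]lithium | [Li]c1c(OCc2ccccc2)cc(OCc2ccccc2)c(Br)c1OCc1ccccc1 | intermediate
13 | 4-{(1R)-1-[3-(benzyloxy)phenoxy]-3-hydroxy-3-[2,4,6-tris(benzyloxy)-3-bromophenyl]propyl}phenyl trifluoromethanesulfonate (both carbinol epimers) | OC(C[C@H](c1ccc(OS(=O)(=O)C(F)(F)F)cc1)Oc1cccc(OCc2ccccc2)c1)c1c(OCc2ccccc2)cc(OCc2ccccc2)c(Br)c1OCc1ccccc1 | intermediate
14 | 4-{(2R,4R)-7-(benzyloxy)-4-[2,4,6-tris(benzyloxy)-3-bromophenyl]chroman-2-yl}phenyl trifluoromethanesulfonate | Brc1c(OCc2ccccc2)cc(OCc2ccccc2)c([C@@H]2C[C@H](c3ccc(OS(=O)(=O)C(F)(F)F)cc3)Oc3cc(OCc4ccccc4)ccc32)c1OCc1ccccc1 | intermediate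
15 | 4-{(2R,4R)-7-(benzyloxy)-4-[2,4,6-tris(benzyloxy)-3-bromophenyl]chroman-2-yl}phenol | Brc1c(OCc2ccccc2)cc(OCc2ccccc2)c([C@@H]2C[C@H](c3ccc(O)cc3)Oc3cc(OCc4ccccc4)ccc32)c1OCc1ccccc1 | intermediate
16 | (2R,4R)-7-(benzyloxy)-2-[4-(benzyloxy)phenyl]-4-[2,4,6-tris(benzyloxy)-3-bromophenyl]chroman | Brc1c(OCc2ccccc2)cc(OCc2ccccc2)c([C@@H]2C[C@H](c3ccc(OCc4ccccc4)cc3)Oc3cc(OCc4ccccc4)ccc32)c1OCc1ccccc1 | intermediate
17 | 9-phenylnonanoic acid | OC(=O)CCCCCCCCc1ccccc1 | starting material
18 | 1-(1H-imidazol-1-yl)-9-phenylnonan-1-one | O=C(CCCCCCCCc1ccccc1)n1ccnc1 | intermediate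
19 | N-methoxy-N-methyl-9-phenylnonanamide | CON(C)C(=O)CCCCCCCCc1ccccc1 | intermediate
20 | {2,4,6-tris(benzyloxy)-3-[(2R,4R)-7-(benzyloxy)-2-[4-(benzyloxy)phenyl]chroman-4-yl]phenyl}lithium | [Li]c1c(OCc2ccccc2)cc(OCc2ccccc2)c([C@@H]2C[C@H](c3ccc(OCc4ccccc4)cc3)Oc3cc(OCc4ccccc4)ccc32)c1OCc1ccccc1 | intermediate
21 | lithium alkoxide of the tetrahedral adduct of 20 and 19 (N-methoxy-N-methyl hemiaminal) | [Li]OC(CCCCCCCCc1ccccc1)(N(C)OC)c1c(OCc2ccccc2)cc(OCc2ccccc2)c([C@@H]2C[C@H](c3ccc(OCc4ccccc4)cc3)Oc3cc(OCc4ccccc4)ccc32)c1OCc1ccccc1 | intermediate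
22 | 1-{2,4,6-tris(benzyloxy)-3-[(2R,4R)-7-(benzyloxy)-2-[4-(benzyloxy)phenyl]chroman-4-yl]phenyl}-9-phenylnonan-1-one | O=C(CCCCCCCCc1ccccc1)c1c(OCc2ccccc2)cc(OCc2ccccc2)c([C@@H]2C[C@H](c3ccc(OCc4ccccc4)cc3)Oc3cc(OCc4ccccc4)ccc32)c1OCc1ccccc1 | intermediate
23 | 1-{2,4,6-trihydroxy-3-[(2R,4R)-7-hydroxy-2-(4-hydroxyphenyl)chroman-4-yl]phenyl}-9-phenylnonan-1-one | O=C(CCCCCCCCc1ccccc1)c1c(O)cc(O)c([C@@H]2C[C@H](c3ccc(O)cc3)Oc3cc(O)ccc32)c1O | target

**Count and risks**

Total step count: 12. Longest linear sequence: 9 steps (1, 2, 3, 4, 7, 8, 9, 11, 12); steps 5–6 and step 10 are side branches.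

Step 8 (ring closure). The cation may lose a proton to give a styrene, whose allylic C2–O bond can then ionise and erode the C2 configuration, or the cation may be attacked without facial preference and give 2,4-trans material. The fallback sets out from aldehyde 8 and comes back at 14. Pinnick oxidation (NaClO2, NaH2PO4, 2-methyl-2-butene) would give (3R)-3-[3-(benzyloxy)phenoxy]-3-[4-(trifluoromethylsulfonyloxy)phenyl]propanoic acid F1. Trifluoroacetic anhydride would then close ring C by intramolecular Friedel–Crafts acylation at the same ring A carbon, giving 4-[(2R)-7-(benzyloxy)-4-oxochroman-2-yl]phenyl trifluoromethanesulfonate F2. Aryllithium 12, transmetallated with CeCl3 to curb enolisation, would add to the ketone to give 4-{(2R)-7-(benzyloxy)-4-hydroxy-4-[2,4,6-tris(benzyloxy)-3-bromophenyl]chroman-2-yl}phenyl trifluoromethanesulfonate F3. Ionic hydrogenation (Et3SiH, CF3CO2H, CH2Cl2, −40 °C) would deliver hydride axially to the tertiary C4 cation, so that both aryl groups end up equatorial, which is 14.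

Step 11 (acyl transfer). The hindered, strongly basic aryllithium may deprotonate the Weinreb amide at its α-carbon instead of adding, so that the debrominated chroman is returned. The fallback sets out from Weinreb amide 19 and comes back at 22. Reduction with i-Bu2AlH at −78 °C would give 9-phenylnonanal F4. Aryllithium 20 should add to this far more electrophilic partner to give 1-{2,4,6-tris(benzyloxy)-3-[(2R,4R)-7-(benzyloxy)-2-[4-(benzyloxy)phenyl]chroman-4-yl]phenyl}-9-phenylnonan-1-ol F5 (both carbinol epimers). Oxidation with Dess–Martin periodinane buffered with NaHCO3 would then give ketone 22.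

Step 3 (Mitsunobu). The activated benzylic, homoallylic oxyphosphonium intermediate may eliminate to the aryl diene, or partly ionise and lower the enantiomeric purity that every later step depends on. The fallback sets out from alcohol 4 and comes back at 8; it cleaves the alkene first, so that the etherification runs on a 3-silyloxy-1-arylpropan-1-ol, a well-used substrate class without allylic hydrogens. Ozonolysis with NaBH4 work-up would give 4-[(1S)-1,3-dihydroxypropyl]phenyl trifluoromethanesulfonate F6. TBSCl and imidazole would protect the primary hydroxyl as 4-[(1S)-3-(tert-butyldimethylsilyloxy)-1-hydroxypropyl]phenyl trifluoromethanesulfonate F7. Mitsunobu reaction with phenol 5 would give, with inversion, 4-{(1R)-1-[3-(benzyloxy)phenoxy]-3-(tert-butyldimethylsilyloxy)propyl}phenyl trifluoromethanesulfonate F8. HF·pyridine would free 4-{(1R)-1-[3-(benzyloxy)phenoxy]-3-hydroxypropyl}phenyl trifluoromethanesulfonate F9, and Dess–Martin oxidation would give aldehyde 8.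

**Further compounds**

F1 | step 8 | (3R)-3-[3-(benzyloxy)phenoxy]-3-[4-(trifluoromethylsulfonyloxy)phenyl]propanoic acid | OC(=O)C[C@H](c1ccc(OS(=O)(=O)C(F)(F)F)cc1)Oc1cccc(OCc2ccccc2)c1
F2 | step 8 | 4-[(2R)-7-(benzyloxy)-4-oxochroman-2-yl]phenyl trifluoromethanesulfonate | O=C1C[C@H](c2ccc(OS(=O)(=O)C(F)(F)F)cc2)Oc2cc(OCc3ccccc3)ccc21
F3 | step 8 | 4-{(2R)-7-(benzyloxy)-4-hydroxy-4-[2,4,6-tris(benzyloxy)-3-bromophenyl]chroman-2-yl}phenyl trifluoromethanesulfonate (both C4 epimers) | OC1(c2c(OCc3ccccc3)cc(OCc3ccccc3)c(Br)c2OCc2ccccc2)C[C@H](c2ccc(OS(=O)(=O)C(F)(F)F)cc2)Oc2cc(OCc3ccccc3)ccc21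
F4 | step 11 | 9-phenylnonanal | O=CCCCCCCCCc1ccccc1
F5 | step 11 | 1-{2,4,6-tris(benzyloxy)-3-[(2R,4R)-7-(benzyloxy)-2-[4-(benzyloxy)phenyl]chroman-4-yl]phenyl}-9-phenylnonan-1-ol (both carbinol epimers) | OC(CCCCCCCCc1ccccc1)c1c(OCc2ccccc2)cc(OCc2ccccc2)c([C@@H]2C[C@H](c3ccc(OCc4ccccc4)cc3)Oc3cc(OCc4ccccc4)ccc32)c1OCc1ccccc1
F6 | step 3 | 4-[(1S)-1,3-dihydroxypropyl]phenyl trifluoromethanesulfonate | OCC[C@H](O)c1ccc(OS(=O)(=O)C(F)(F)F)cc1
F7 | step 3 | 4-[(1S)-3-(tert-butyldimethylsilyloxy)-1-hydroxypropyl]phenyl trifluoromethanesulfonate | CC(C)(C)[Si](C)(C)OCC[C@H](O)c1ccc(OS(=O)(=O)C(F)(F)F)cc1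
F8 | step 3 | 4-{(1R)-1-[3-(benzyloxy)phenoxy]-3-(tert-butyldimethylsilyloxy)propyl}phenyl trifluoromethanesulfonate | CC(C)(C)[Si](C)(C)OCC[C@H](c1ccc(OS(=O)(=O)C(F)(F)F)cc1)Oc1cccc(OCc2ccccc2)c1
F9 | step 3 | 4-{(1R)-1-[3-(benzyloxy)phenoxy]-3-hydroxypropyl}phenyl trifluoromethanesulfonate | OCC[C@H](c1ccc(OS(=O)(=O)C(F)(F)F)cc1)Oc1cccc(OCc2ccccc2)c1
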